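**Plan** (ring numbering: C1 ketone, C2 bearing C7H2O, C3 =CH, C4 O-tiglate, C5 isopropyl with methine C8, C6 OAc; acyclic intermediates keep these numbers)
- Feature: C6 is a carbinol carbon between the C1 ketone and C5, and C5 carries the three-carbon branch at C8. This is the hydroxyl/isopropenyl pattern of isopulegol, so the ring opens at C5–C6 into a C6 aldehyde and a C5=C8 prenyl alkene.
- Cuts, in retrosynthetic order: the ester C–O bonds (C7–O and C4–O tiglates, the latter with inversion; the C6 acetate), the ring bond C5–C6 (carbonyl-ene), C1–C2 (alkenyllithium plus glycolic Weinreb amide), C3–C4 (alkynylation of 3-methylbut-2-enal).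
- Forward: alkynylation joins C7–C2≡C3 to C4–C5=C8, directed hydroalumination/iodination fixes the Z C2=C3 alkene, acylation adds C1–C6, oxidation gives the vinyl glyoxal, and the only ring closes in the ene step. Acetylation, hydrogenation, desilylation and a double Mitsunobu esterification finish the route.
- Stereochemistry: C4 comes from the catalytic asymmetric alkynylation and is carried as the 4-epimer. C5 and C6 arise in the ene closure under control of C4 (4,5-trans, 5,6-trans). C4 is corrected by SN2 inversion in the last step.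

Key step: step 9

Assumption: the TBS ether of propargyl alcohol (5) is taken as a catalogue compound (otherwise one silylation from propargyl alcohol); TBS = tert-butyldimethylsilyl, TES = triethylsilyl.
Assumption: (R,R)-ProPhenol is taken to deliver the alkynyl group to the Re face of the enal, giving (S)-7; the configuration would be checked by MTPA ester analysis and the (S,S)-ligand used if the sense were opposite.

**Step 1**
Reactants: 1 methyl glycolate
Product: 2 methyl 2-(triethylsilyloxy)acetate
Conditions: TESCl, imidazole, CH2Cl2, 0 °C → rt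
Reagents that add atoms: chlorotriethylsilane, CC[Si](CC)(CC)Cl
Why: Imidazole-promoted silylation of a primary alcohol should proceed cleanly and gives a glycolate oxygen that can later be unmasked in the presence of TBS ethers.

**Step 2**
Reactants: 2 methyl 2-(triethylsilyloxy)acetate
Product: 3 N-methoxy-N-methyl-2-(triethylsilyloxy)acetamide
Conditions: MeNH(OMe)·HCl, i-PrMgCl, THF, −20 → 0 °C; then H2O
Reagents that add atoms: N,O-dimethylhydroxylamine hydrochloride, CNOC.Cl
Why: The chloromagnesium amide of N,O-dimethylhydroxylamine, made in the flask, should convert the methyl ester directly into the Weinreb amide (ester aminolysis) without touching the silyl ether.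

**Step 3**
Reactants: 4 3-methylbut-2-enal; 5 tert-butyldimethyl(prop-2-yn-1-yloxy)silane
Product: 7 (4S)-7-(tert-butyldimethylsilyloxy)-2-methylhept-2-en-5-yn-4-ol, via alkynyl(methyl)zinc 6 (not isolated)
Conditions: ZnMe2 (3 equiv), (R,R)-ProPhenol (20 mol %), Ph3P=O (40 mol %), 5 (3 equiv), toluene, 0 → 4 °C; then H2O
Reagents that add atoms: none
Why: Catalytic asymmetric alkynylation of an aldehyde: the zinc alkynylide formed from 5 and ZnMe2 adds 1,2 to the enal inside the dinuclear zinc–ProPhenol pocket, and the ligand sets the C4 stereocentre (S).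

**Step 4**
Reactants: 7 (4S)-7-(tert-butyldimethylsilyloxy)-2-methylhept-2-en-5-yn-4-ol
Product: 9 (2Z,4S)-1-(tert-butyldimethylsilyloxy)-2-iodo-6-methylhepta-2,5-dien-4-ol, via sodium alkenylaluminate 8 (not isolated)
Conditions: NaAlH2(OCH2CH2OMe)2 (1.5 equiv), THF, 0 °C; then I2, THF, −78 °C; aq. work-up
Reagents that add atoms: iodine, II
Why: Hydroxyl-directed trans-hydroalumination of a propargylic alcohol: the aluminium alkoxide delivers hydride to the proximal alkyne carbon (C3) through a five-membered oxa-aluminacycle, and iodine cleaves the C2–Al bond with retention, so iodine sits on C2 cis to C4 as the ring requires.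

**Step 5**
Reactants: 9 (2Z,4S)-1-(tert-butyldimethylsilyloxy)-2-iodo-6-methylhepta-2,5-dien-4-ol
Product: 10 (2Z,4S)-1,4-bis(tert-butyldimethylsilyloxy)-2-iodo-6-methylhepta-2,5-diene
Conditions: TBSCl, imidazole, DMF, rt
Reagents that add atoms: tert-butyldimethylsilyl chloride, CC(C)(C)[Si](C)(C)Cl
Why: Standard silylation of a secondary allylic alcohol; the ether must be in place before C1 becomes a ketone, because a free Z-γ-hydroxy enone would close to a furan.

**Step 6**
Reactants: 10 (2Z,4S)-1,4-bis(tert-butyldimethylsilyloxy)-2-iodo-6-methylhepta-2,5-diene; 3 N-methoxy-N-methyl-2-(triethylsilyloxy)acetamide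
Product: 13 (3Z,5S)-5-(tert-butyldimethylsilyloxy)-3-[(tert-butyldimethylsilyloxy)methyl]-7-methyl-1-(triethylsilyloxy)octa-3,6-dien-2-one, via alkenyllithium 11 (not isolated), via lithium hemiaminal adduct 12 (not isolated)
Conditions: t-BuLi (2.05 equiv), Et2O, −78 °C; then 3, −78 → −40 °C; then H2O
Reagents that add atoms: none
Why: Iodine–lithium exchange at −78 °C in ether should outrun silyl migration and keeps the alkene geometry, and the Weinreb amide forms a chelated tetrahedral adduct that releases the ketone only on work-up (Weinreb ketone synthesis).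

**Step 7**
Reactants: 13 (3Z,5S)-5-(tert-butyldimethylsilyloxy)-3-[(tert-butyldimethylsilyloxy)methyl]-7-methyl-1-(triethylsilyloxy)octa-3,6-dien-2-one
Product: 14 (3Z,5S)-5-(tert-butyldimethylsilyloxy)-3-[(tert-butyldimethylsilyloxy)methyl]-1-hydroxy-7-methylocta-3,6-dien-2-one
Conditions: PPTS (cat.), MeOH/CH2Cl2, 0 °C
Reagents that add atoms: none
Why: Selective acid-catalysed desilylation: a primary TES ether is solvolysed far faster than primary or secondary TBS ethers, so only the C6 oxygen should be freed.

**Step 8**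
Reactants: 14 (3Z,5S)-5-(tert-butyldimethylsilyloxy)-3-[(tert-butyldimethylsilyloxy)methyl]-1-hydroxy-7-methylocta-3,6-dien-2-one
Product: 15 (3Z,5S)-5-(tert-butyldimethylsilyloxy)-3-[(tert-butyldimethylsilyloxy)methyl]-7-methyl-2-oxoocta-3,6-dienal
Conditions: Dess–Martin periodinane, NaHCO3, CH2Cl2, 0 °C → rt; filtration, azeotropic drying with toluene; used at once
Reagents that add atoms: none
Why: Dess–Martin oxidation of a primary α-ketol should stop at the α-keto aldehyde under buffered, non-aqueous conditions and leaves silyl ethers and both alkenes alone.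

**Step 9**
Reactants: 15 (3Z,5S)-5-(tert-butyldimethylsilyloxy)-3-[(tert-butyldimethylsilyloxy)methyl]-7-methyl-2-oxoocta-3,6-dienal
Product: 16 (4R,5R,6R)-4-(tert-butyldimethylsilyloxy)-2-[(tert-butyldimethylsilyloxy)methyl]-6-hydroxy-5-(prop-1-en-2-yl)cyclohex-2-en-1-one
Conditions: Me2AlCl (2.2 equiv), CH2Cl2, −78 → −40 °C; then H2O
Reagents that add atoms: none
Why: Two equivalents of Me2AlCl should bind the 1,2-dicarbonyl unit as a chelated dimethylaluminium cation; C5 of the prenyl alkene then attacks the aldehyde carbon C6 while a hydrogen of a C8 methyl group passes to the aldehyde oxygen in a concerted, asynchronous ene process, after which the aluminium-bound alcohol loses methane so that no free acid is released. The closest known reactions are the Lewis-acid type 1 intramolecular carbonyl-ene cyclisation of citronellal to isopulegol and the ene reactions of glyoxylates and glyoxals. The cyclohexenone ring closes by C5–C6 bond formation through a six-membered chair-like transition state in which both the C5=C8 alkene and the C6=O group are exocyclic to the forming ring (6-exo), the Z-enone C1–C2=C3–C4 serving as the preformed four-atom tether. C5 is set by C4: allylic 1,3-strain with the cis methyl group of the prenyl unit holds H4 in the alkene plane, so the tether delivers C6 to the face anti to the OTBS group (4,5-trans); C6 is set by the chelate, which holds the aldehyde oxygen syn to the C1 carbonyl and therefore equatorial in the chair (5,6-trans, as in isopulegol). The step needs the aldehyde and not the ketone to act as enophile (it is the more electrophilic carbonyl and the only one that gives a six-membered ring), ene transfer over chloride capture or methyl addition (low temperature and a proton-scavenging alkylaluminium), and a Z-enone so that C5 and C6 can meet (fixed in step 4).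

**Step 10**
Reactants: 16 (4R,5R,6R)-4-(tert-butyldimethylsilyloxy)-2-[(tert-butyldimethylsilyloxy)methyl]-6-hydroxy-5-(prop-1-en-2-yl)cyclohex-2-en-1-one
Product: 17 (4R,5R,6R)-6-acetoxy-4-(tert-butyldimethylsilyloxy)-2-[(tert-butyldimethylsilyloxy)methyl]-5-(prop-1-en-2-yl)cyclohex-2-en-1-one
Conditions: Ac2O, pyridine, DMAP (cat.), CH2Cl2, 0 °C
Reagents that add atoms: acetic anhydride, CC(=O)OC(C)=O
Why: DMAP-catalysed acetylation of the secondary α-ketol touches no stereocentre, and the trans-diequatorial C5/C6 arrangement is the stable one should C6 enolise.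

**Step 11**
Reactants: 17 (4R,5R,6R)-6-acetoxy-4-(tert-butyldimethylsilyloxy)-2-[(tert-butyldimethylsilyloxy)methyl]-5-(prop-1-en-2-yl)cyclohex-2-en-1-one
Product: 18 (4R,5R,6R)-6-acetoxy-4-(tert-butyldimethylsilyloxy)-2-[(tert-butyldimethylsilyloxy)methyl]-5-isopropylcyclohex-2-en-1-one
Conditions: H2 (1 atm), RhCl(PPh3)3 (cat.), benzene, rt
Reagents that add atoms: none
Why: Homogeneous hydrogenation with RhCl(PPh3)3 reduces a 1,1-disubstituted alkene much faster than a trisubstituted conjugated one (the carvone to carvotanacetone selectivity), so only the isopropenyl group should be saturated.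

**Step 12**
Reactants: 18 (4R,5R,6R)-6-acetoxy-4-(tert-butyldimethylsilyloxy)-2-[(tert-butyldimethylsilyloxy)methyl]-5-isopropylcyclohex-2-en-1-one
Product: 19 (4R,5S,6R)-6-acetoxy-4-hydroxy-2-(hydroxymethyl)-5-isopropylcyclohex-2-en-1-one
Conditions: HF·pyridine, pyridine, THF, 0 °C → rt
Reagents that add atoms: none
Why: Buffered fluoride cleavage removes both TBS ethers under conditions that should leave the acetate and the enone intact (the change of descriptor at C5 is a priority change only).

**Step 13**
Reactants: 19 (4R,5S,6R)-6-acetoxy-4-hydroxy-2-(hydroxymethyl)-5-isopropylcyclohex-2-en-1-one; 20 tiglic acid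
Product: 22 (4S,5S,6R)-6-acetoxy-5-isopropyl-4-[(E)-2-methylbut-2-enoyloxy]-2-{[(E)-2-methylbut-2-enoyloxy]methyl}cyclohex-2-en-1-one, via C7 mono-tiglate 21 (not isolated)
Conditions: 20 (3 equiv), PPh3 (3 equiv), DIAD (3 equiv), THF, 0 °C → rt
Reagents that add atoms: none
Why: Mitsunobu esterification: the primary allylic C7 alcohol is acylated first, and the allylic C4 oxyphosphonium is then displaced by tiglate in an SN2 step with inversion (4R → 4S), the C5 hydrogen being cis to the leaving group so that anti-elimination cannot compete.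

**Compound list**
1 | methyl glycolate | COC(=O)CO | starting material
2 | methyl 2-(triethylsilyloxy)acetate | CC[Si](CC)(CC)OCC(=O)OC | intermediate
3 | N-methoxy-N-methyl-2-(triethylsilyloxy)acetamide | CC[Si](CC)(CC)OCC(=O)N(C)OC | intermediate
4 | 3-methylbut-2-enal | CC(C)=CC=O | starting material
5 | tert-butyldimethyl(prop-2-yn-1-yloxy)silane | C#CCO[Si](C)(C)C(C)(C)C | starting material
6 | [3-(tert-butyldimethylsilyloxy)prop-1-yn-1-yl](methyl)zinc | C[Zn]C#CCO[Si](C)(C)C(C)(C)C | intermediate (not isolated)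
7 | (4S)-7-(tert-butyldimethylsilyloxy)-2-methylhept-2-en-5-yn-4-ol | CC(C)=C[C@H](O)C#CCO[Si](C)(C)C(C)(C)C | intermediate
8 | sodium alkenylaluminate from 7: five-membered oxa-aluminacycle with Al on C2 and the C4 oxygen, two 2-methoxyethoxy groups on Al | [Na+].COCCO[Al-]1(OCCOC)O[C@@H](C=C(C)C)C=C1CO[Si](C)(C)C(C)(C)C | intermediate (not isolated)
9 | (2Z,4S)-1-(tert-butyldimethylsilyloxy)-2-iodo-6-methylhepta-2,5-dien-4-ol | CC(C)=C[C@H](O)/C=C(I)/CO[Si](C)(C)C(C)(C)C | intermediate
10 | (2Z,4S)-1,4-bis(tert-butyldimethylsilyloxy)-2-iodo-6-methylhepta-2,5-diene | CC(C)=C[C@H](O[Si](C)(C)C(C)(C)C)/C=C(I)/CO[Si](C)(C)C(C)(C)C | intermediate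
11 | alkenyllithium from 10 (lithium in place of iodine, geometry retained) | CC(C)=C[C@H](O[Si](C)(C)C(C)(C)C)/C=C([Li])/CO[Si](C)(C)C(C)(C)C | intermediate (not isolated)
12 | lithium alkoxide of the N-methoxy-N-methyl hemiaminal from addition of 11 to 3 (tetrahedral C1, configuration undefined) | CC(C)=C[C@H](O[Si](C)(C)C(C)(C)C)/C=C(CO[Si](C)(C)C(C)(C)C)\C(O[Li])(CO[Si](CC)(CC)CC)N(C)OC | intermediate (not isolated)
13 | (3Z,5S)-5-(tert-butyldimethylsilyloxy)-3-[(tert-butyldimethylsilyloxy)methyl]-7-methyl-1-(triethylsilyloxy)octa-3,6-dien-2-one | CC[Si](CC)(CC)OCC(=O)/C(CO[Si](C)(C)C(C)(C)C)=C\[C@@H](O[Si](C)(C)C(C)(C)C)C=C(C)C | intermediate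
14 | (3Z,5S)-5-(tert-butyldimethylsilyloxy)-3-[(tert-butyldimethylsilyloxy)methyl]-1-hydroxy-7-methylocta-3,6-dien-2-one | OCC(=O)/C(CO[Si](C)(C)C(C)(C)C)=C\[C@@H](O[Si](C)(C)C(C)(C)C)C=C(C)C | intermediate
15 | (3Z,5S)-5-(tert-butyldimethylsilyloxy)-3-[(tert-butyldimethylsilyloxy)methyl]-7-methyl-2-oxoocta-3,6-dienal | O=CC(=O)/C(CO[Si](C)(C)C(C)(C)C)=C\[C@@H](O[Si](C)(C)C(C)(C)C)C=C(C)C | intermediate
16 | (4R,5R,6R)-4-(tert-butyldimethylsilyloxy)-2-[(tert-butyldimethylsilyloxy)methyl]-6-hydroxy-5-(prop-1-en-2-yl)cyclohex-2-en-1-one | CC(C)(C)[Si](C)(C)OCC1=C[C@@H](O[Si](C)(C)C(C)(C)C)[C@H](C(C)=C)[C@@H](O)C1=O | intermediate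
17 | (4R,5R,6R)-6-acetoxy-4-(tert-butyldimethylsilyloxy)-2-[(tert-butyldimethylsilyloxy)methyl]-5-(prop-1-en-2-yl)cyclohex-2-en-1-one | CC(C)(C)[Si](C)(C)OCC1=C[C@@H](O[Si](C)(C)C(C)(C)C)[C@H](C(C)=C)[C@@H](OC(C)=O)C1=O | intermediate
18 | (4R,5R,6R)-6-acetoxy-4-(tert-butyldimethylsilyloxy)-2-[(tert-butyldimethylsilyloxy)methyl]-5-isopropylcyclohex-2-en-1-one | CC(C)(C)[Si](C)(C)OCC1=C[C@@H](O[Si](C)(C)C(C)(C)C)[C@H](C(C)C)[C@@H](OC(C)=O)C1=O | intermediate
19 | (4R,5S,6R)-6-acetoxy-4-hydroxy-2-(hydroxymethyl)-5-isopropylcyclohex-2-en-1-one | OCC1=C[C@@H](O)[C@H](C(C)C)[C@@H](OC(C)=O)C1=O | intermediate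
20 | tiglic acid, (E)-2-methylbut-2-enoic acid | C/C=C(\C)C(=O)O | starting material
21 | (4R,5S,6R)-6-acetoxy-4-hydroxy-5-isopropyl-2-{[(E)-2-methylbut-2-enoyloxy]methyl}cyclohex-2-en-1-one | C/C=C(\C)C(=O)OCC1=C[C@@H](O)[C@H](C(C)C)[C@@H](OC(C)=O)C1=O | intermediate (not isolated)
22 | (4S,5S,6R)-6-acetoxy-5-isopropyl-4-[(E)-2-methylbut-2-enoyloxy]-2-{[(E)-2-methylbut-2-enoyloxy]methyl}cyclohex-2-en-1-one (CNP0218511.1) | C/C=C(\C)C(=O)OCC1=C[C@H](OC(=O)/C(C)=C/C)[C@H](C(C)C)[C@@H](OC(C)=O)C1=O | target

**Step count**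
Total: 13 steps (two for amide 3, eleven in the main line). Longest linear sequence: 11 steps (4 and 5 to 22, steps 3–13).

**Steps most likely to fail**

Step 9. The keto aldehyde may hydrate or oligomerise before it cyclises. Aluminium may transfer a methyl group, or chloride may be captured after a stepwise Prins-type addition. Facial control at C6 would be lost if the dicarbonyl unit reacts unchelated; a C6 epimer alone could be corrected by base equilibration of acetate 17. The fallback lowers the oxidation level at C1 so that an ordinary α-silyloxy aldehyde is the enophile. It sets out from 13 and rejoins the route at 16.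
- Reduction of 13 with NaBH4/CeCl3·7H2O in MeOH at −78 °C should give (3Z,5S)-5-(tert-butyldimethylsilyloxy)-3-[(tert-butyldimethylsilyloxy)methyl]-7-methyl-1-(triethylsilyloxy)octa-3,6-dien-2-ol F1 as a mixture of carbinol epimers, which is of no consequence.
- TESCl/imidazole converts it into the 1,2-bis(triethylsilyloxy) diene F2.
- Swern conditions ((COCl)2, DMSO, then Et3N) oxidise the primary TES ether directly, leaving secondary silyl ethers, to give (3Z,5S)-5-(tert-butyldimethylsilyloxy)-3-[(tert-butyldimethylsilyloxy)methyl]-7-methyl-2-(triethylsilyloxy)octa-3,6-dienal F3.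
- Me2AlCl in CH2Cl2 at −78 °C closes the ring in the citronellal manner to (1R,5R,6R)-5-(tert-butyldimethylsilyloxy)-3-[(tert-butyldimethylsilyloxy)methyl]-6-(prop-1-en-2-yl)-2-(triethylsilyloxy)cyclohex-3-en-1-ol F4.
- PPTS in MeOH removes the TES group to give the cyclohex-3-ene-1,2-diol F5.
- MnO2 in CH2Cl2 oxidises only the allylic carbinol and delivers 16.

Step 13. SN2 displacement at C4 next to the isopropyl-bearing carbon may be slow with a weakly acidic carboxylic acid, leaving the C4 alcohol unreacted or acylated with retention through an acyloxyphosphonium path. The fallback replaces redox condensation by sulfonate displacement. It sets out from 19 and ends at 22.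
- One equivalent of 20 with EDC·HCl and catalytic DMAP at −20 °C acylates the primary alcohol only and gives 21.
- MsCl/Et3N at −20 °C gives (4R,5R,6R)-6-acetoxy-5-isopropyl-4-(methanesulfonyloxy)-2-{[(E)-2-methylbut-2-enoyloxy]methyl}cyclohex-2-en-1-one F6.
- Caesium (E)-2-methylbut-2-enoate F7, made from 20 and Cs2CO3, with 18-crown-6 in toluene displaces the allylic mesylate with inversion to give 22.

Step 6. The alkenyllithium may suffer silyl migration from the C4 oxygen to C2 (retro-Brook) or β-elimination of the C7 silyloxide before it is acylated. The fallback avoids organolithium chemistry. It sets out from 2 and 10 and rejoins at 13.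
- i-Bu2AlH in CH2Cl2 at −78 °C reduces 2 to 2-(triethylsilyloxy)acetaldehyde F8.
- CrCl2 with catalytic NiCl2 in DMF couples 10 with F8 (Nozaki–Hiyama–Kishi reaction, alkene geometry retained) to give the allylic alcohol F1 described above.
- Dess–Martin oxidation of that alcohol gives 13.

**Further compounds**
F1 | step 9 | (3Z,5S)-5-(tert-butyldimethylsilyloxy)-3-[(tert-butyldimethylsilyloxy)methyl]-7-methyl-1-(triethylsilyloxy)octa-3,6-dien-2-ol (C2 epimers) | CC[Si](CC)(CC)OCC(O)/C(CO[Si](C)(C)C(C)(C)C)=C\[C@@H](O[Si](C)(C)C(C)(C)C)C=C(C)C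
F2 | step 9 | (3Z,5S)-5-(tert-butyldimethylsilyloxy)-3-[(tert-butyldimethylsilyloxy)methyl]-7-methyl-1,2-bis(triethylsilyloxy)octa-3,6-diene (C2 epimers) | CC[Si](CC)(CC)OCC(O[Si](CC)(CC)CC)/C(CO[Si](C)(C)C(C)(C)C)=C\[C@@H](O[Si](C)(C)C(C)(C)C)C=C(C)C
F3 | step 9 | (3Z,5S)-5-(tert-butyldimethylsilyloxy)-3-[(tert-butyldimethylsilyloxy)methyl]-7-methyl-2-(triethylsilyloxy)octa-3,6-dienal (C2 epimers) | O=CC(O[Si](CC)(CC)CC)/C(CO[Si](C)(C)C(C)(C)C)=C\[C@@H](O[Si](C)(C)C(C)(C)C)C=C(C)C
F4 | step 9 | (1R,5R,6R)-5-(tert-butyldimethylsilyloxy)-3-[(tert-butyldimethylsilyloxy)methyl]-6-(prop-1-en-2-yl)-2-(triethylsilyloxy)cyclohex-3-en-1-ol (C2 epimers) | CC(C)(C)[Si](C)(C)OCC1=C[C@@H](O[Si](C)(C)C(C)(C)C)[C@H](C(C)=C)[C@@H](O)C1O[Si](CC)(CC)CC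
F5 | step 9 | (1R,5R,6R)-5-(tert-butyldimethylsilyloxy)-3-[(tert-butyldimethylsilyloxy)methyl]-6-(prop-1-en-2-yl)cyclohex-3-ene-1,2-diol (C2 epimers) | CC(C)(C)[Si](C)(C)OCC1=C[C@@H](O[Si](C)(C)C(C)(C)C)[C@H](C(C)=C)[C@@H](O)C1O
F6 | step 13 | (4R,5R,6R)-6-acetoxy-5-isopropyl-4-(methanesulfonyloxy)-2-{[(E)-2-methylbut-2-enoyloxy]methyl}cyclohex-2-en-1-one | C/C=C(\C)C(=O)OCC1=C[C@@H](OS(C)(=O)=O)[C@H](C(C)C)[C@@H](OC(C)=O)C1=O
F7 | step 13 | caesium (E)-2-methylbut-2-enoate | [Cs+].C/C=C(\C)C(=O)[O-]
F8 | step 6 | 2-(triethylsilyloxy)acetaldehyde | CC[Si](CC)(CC)OCC=O
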